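## The problem

The target 41 is a C24 acid, numbered here from the carboxyl carbon C1 to the vinyl terminus C24. A 1,2-dioxane (O–O between C3 and C6, acetic acid arm on C3) is joined through the C6–C7 bond to a tetrahydrofuran (C7–C10, oxygen between C7 and C10), and C10 carries a fourteen-carbon chain with a 17Z,19E-diene and a terminal C23=C24 alkene. The four stereocentres (3R,6R,7S,10R) place the substituents trans across the tetrahydrofuran oxygen, erythro at C6/C7 and trans across the peroxide. C7 can direct C10 (1,3 across the ring oxygen) and C6 (1,2, by chelation to the ring oxygen). C3 lies beyond the peroxide, out of reach of substrate control, and must come from a reagent and then be transferred by a stereospecific displacement. The O–O bond does not survive hydrogenation, phosphines, phosphorus ylides or low-valent metals, and strong base fragments it at C3–H or C6–H (Kornblum–DeLaMare). The triene excludes hydrogenation, ozone and electrophilic oxidants once it is in place, and the β-peroxy acid can ring-open by retro-oxa-Michael reaction if C2 is enolised. The order is therefore fixed: saturate first, build the triene second, close the peroxide last. The enabling feature is that C10 is an ether carbon whose chain begins with carbons that can arrive as an allyl group migrating from the ring oxygen, while C6–C9 with the oxygenated C7 stereocentre is L-malic acid (used as its dimethyl ester 1). A C9 ketone with a diazo carbon at C10 and an O-allyl group on C7 is thus set up for oxonium ylide formation and [2,3] shift.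

## Retrosynthesis

**41 back to 38 (C1 oxidation level).** No skeletal bond is cut. The acid is taken back to alcohol 39 and its silyl ether 38, because a carboxyl derivative at C1 would turn any leaving group on C3 into a β-elimination substrate during peroxide formation. The neighbouring option, keeping the acid and closing the ring by peroxide conjugate addition to a C2=C3 enoate, would set C3 only through a weak conformational preference. The forward steps must spare O–O and the triene, which points to buffered fluoride and an oxoammonium oxidation.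

**38 back to 36 and 35 (both C–O bonds of the peroxide).** Cutting C3–O and C6–O together leads to bis-mesylate 36 and diol 35. Each bond is then made by SN2 alkylation of H2O2 with inversion, so the trans-dioxane follows stereospecifically from a (3S,6S)-diol. Cutting only one C–O bond would require a secondary hydroperoxide to be carried through earlier steps. Precursor 35 has no peroxide at all. The forward reaction needs intermolecular attack at the unhindered C3 and then 6-exo-tet closure at C6, which is flanked by the ring oxygen, to outrun elimination.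

**35 back to 34, then to 23 and 31 (C5–C6).** This cut makes C6 from C7: Cram-chelate addition to α-alkoxy aldehyde 23 gives the threo (6S) alcohol, exactly the configuration the later inversion needs. It also imports C3 ready-made in the five-carbon iodide 31. A cut at C6–C7 would put C7 at risk, and a cut at C4–C5 would leave C6 to be set separately. In 31 the C3 oxygen carries a triethylsilyl group and the C1 oxygen a tert-butyldiphenylsilyl group, so that only C3–OH is freed before sulfonylation.

**31 back to 24 (C3–C4).** Iodide 31 comes from alcohol 30, made by ozonolysis and reduction of alkene 28 via aldehyde 29. Alkene 28 is the silyl ether of homoallylic alcohol 27, and 27 arises by reagent-controlled allylation of aldehyde 26 (from 25 and propane-1,3-diol 24). This is the only stereocentre of the target that needs an external chiral reagent. The terminal alkene of 27 is a masked C5 hydroxymethyl group.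

**23 back to 17 and 19 (C17=C18).** Aldehyde 23 comes from alcohol 22 and silyl ether 21. The diene is cut at C17=C18 because a non-stabilised ylide (20, from phosphonium salt 17) and E-enal 19 give the Z-alkene while carrying the E-alkene through. A cut at C18–C19 would need a separately made vinyl halide and vinyl metal. Enal 19 is the two-carbon homologue of pent-4-enal 18. The olefination must precede the peroxide and follow every hydrogenation.

**17 back to 13 and 14 (C12=C13).** Salt 17 comes from bromide 16, the hydrogenation product of 15. The C12=C13 bond of 15 is cut by cross metathesis into allyl tetrahydrofuran 13 and 6-bromohex-1-ene 14, so the allyl group left by the key step serves as the chain handle. Saturation is placed here, where no other alkene exists.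

**13 back to 10 (C9 oxygen).** The C9 methylene is taken back to thiocarbonyl derivative 12, alcohol 11 and ketone 10, the retron of the ylide rearrangement. A radical deoxygenation is preferred over hydrazone reductions, which can expel the neighbouring ring oxygen.

**10 back to 8 (O–C10 and C10–C11, the key cut).** Both bonds are cut to reach the acyclic diazoketone 8 with one stereocentre. Ring closures by etherification at C10 or C7 would need C10 configured beforehand in a separate asymmetric step. Here C7 sets C10 during ring formation via oxonium ylide 9. The forward reaction must favour ylide formation over C–H insertion and the [2,3] over the [1,2] shift, and deliver the allyl group trans to the C7 substituent.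

**8 back to 1 and 4 (C9–C10 and O–allyl).** Diazoketone 8 comes from acid 6 by acylation of CH2N2 via mixed anhydride 7. Acid 6 comes from ester 5, the O-allyl ether formed from alcohol 3 and imidate 4. Alcohol 3 is the silyl ether of diol 2, obtained by hydroxyl-directed reduction of dimethyl L-malate 1. C6 is carried as a silyloxymethyl group, not an ester. An ester on C7 would weaken the ether oxygen as a nucleophile, offer its own carbonyl oxygen to the carbenoid, and leave the product prone to β-elimination of the ring oxygen.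

## Roads not taken

**Alternative 1:** The dioxane would be cut at C3–C4. A Lewis acid (SnCl4 or Me3SiOTf) would ionise a monoperoxyacetal at C3 whose peroxide oxygen already sits on C6. The silicon-bearing carbon C4 of a Z-vinylsilane would attack the peroxycarbenium ion, and loss of silicon would give the 3,6-dihydro-1,2-dioxine A1.
- Merits: the ring is closed by C–C bond formation, C3 is created in the cyclisation without a separate chiral fragment, and no bis-sulfonate is needed. On that count it is more economical than the chosen plan, which spends six steps on iodide 31.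
- Weak points: it needs a C6 hydroperoxide of defined configuration next to the tetrahydrofuran, made by an intermolecular displacement at the most hindered carbon or by a non-selective radical hydroperoxidation. That hydroperoxide must survive vinylsilane construction. Vinylsilane capture of peroxycarbenium ions is less secure than the allylsilane version and competes with Lewis-acid fragmentation of the peroxide. C3 would rest on a kinetic preference, not a stereospecific event.
- A1 still needs its C4=C5 bond reduced without touching O–O, and carries only a silyl ether at C17, so the triene would have to be built with ylide chemistry in the presence of the peroxide.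
- The chosen plan sets against this a stereospecific origin for both C3 and C6 and a peroxide that appears only after the triene is complete.

**Alternative 2:** Both rings would be made in one operation from a pyran derived from Cyrene A2. The ring oxygen would displace an equatorial C7 triflate to give a bicyclic oxonium ion, and the distal oxygen of a C3 perketal would open it at C6, forming O–C7 and OO–C6 and giving A3.
- Merits: A3 is the same compound as 38 of the present route. If the cascade worked it would reach that intermediate with both inversions stereospecific and the erythro C6/C7 relationship following automatically from anti opening. In elegance and in late-stage step count it would be better.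
- Weak points: the cascade has no close model. A peroxide oxygen is a poor nucleophile for an oxonium ion and must shed an oxocarbenium fragment to complete the transfer. Triflate return, solvent capture and elimination compete. The ionising medium generates cations in the presence of the triene. C3 and C10 still need their own asymmetric steps on the pyran.
- The chosen plan sets against this a sequence in which every step has a known counterpart, with a catalytic ring closure whose stereochemical course is established.

**Alternative 3:** Both rings would be cut at their C4=C5 and C8=C9 positions. A tetraene with vinyl groups on C3, C6, C7 and C10, built on a C6–C7 diol core from diethyl L-tartrate A4, would undergo double ring-closing metathesis with second-generation Grubbs catalyst to give A5.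
- Merits: both rings close in one catalytic step, dialkyl peroxides tolerate ruthenium carbenes, and the C6/C7 pair comes from a cheap source. The ring closure itself is likely to be more efficient than a double displacement with H2O2.
- Weak points: the acyclic bis-allylic peroxide must be assembled by alkylating a secondary allylic hydroperoxide with a secondary allylic sulfonate, where direct and allylic substitution compete. C3 and C10 each need a separate asymmetric step. The C6-vinyl/C10-vinyl pairing would give a six-membered dihydropyran instead of the intended rings.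
- Both ring alkenes of A5 must then be saturated with diimide in the presence of O–O, before any triene exists, so the side chain again has to be finished next to the peroxide.
- The chosen plan sets against this substrate control of C10 by C7, ring systems that are saturated from the outset, and a triene built before the peroxide.

Key step: step 6

Remark on the chemistry: 11 and 12 are carried as mixtures of epimers at the former C9 (deleted in step 9) and 15 as an E/Z mixture (saturated in step 11), so their SMILES leave these elements open.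

## Route

Step 1
Reactants: 1 dimethyl (S)-malate (dimethyl L-malate)
Product: 2 methyl (S)-3,4-dihydroxybutanoate
Conditions: BH3·SMe2, NaBH4 (5 mol %), THF, 0 °C to rt; MeOH quench
Reagents that add atoms: none
Why: Hydroxyl-directed borane reduction: the C7 hydroxyl forms an alkoxyborane that delivers hydride only to the adjacent ester (C6), a standard chemoselective reduction of malate diesters; C7 is not touched.

Step 2
Reactants: 2 methyl (S)-3,4-dihydroxybutanoate
Product: 3 methyl (S)-4-[(tert-butyldiphenylsilyl)oxy]-3-hydroxybutanoate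
Conditions: TBDPSCl, imidazole, CH2Cl2, 0 °C
Reagents that add atoms: tert-butylchlorodiphenylsilane, CC(C)(C)[Si](Cl)(c1ccccc1)c1ccccc1
Why: Selective silylation of the primary hydroxyl by a bulky chlorosilane; the group is chosen to survive every step up to step 15.

Step 3
Reactants: 3 methyl (S)-4-[(tert-butyldiphenylsilyl)oxy]-3-hydroxybutanoate; 4 allyl 2,2,2-trichloroacetimidate
Product: 5 methyl (S)-3-(allyloxy)-4-[(tert-butyldiphenylsilyl)oxy]butanoate
Conditions: TfOH (5 mol %), cyclohexane/CH2Cl2 2:1, rt
Reagents that add atoms: none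
Why: Acid-catalysed O-alkylation with a trichloroacetimidate; the absence of base avoids β-elimination or retro-aldol cleavage of the β-hydroxy ester and silyl migration.

Step 4
Reactants: 5 methyl (S)-3-(allyloxy)-4-[(tert-butyldiphenylsilyl)oxy]butanoate
Product: 6 (S)-3-(allyloxy)-4-[(tert-butyldiphenylsilyl)oxy]butanoic acid
Conditions: LiOH·H2O, THF/H2O 3:1, 0 °C; then 1 M HCl to pH 3
Reagents that add atoms: lithium hydroxide, [Li+].[OH-]
Why: Ester saponification at low temperature, where hydrolysis is faster than β-elimination of the allyloxy group; the silyl ether is stable to these conditions.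

Step 5
Reactants: 6 (S)-3-(allyloxy)-4-[(tert-butyldiphenylsilyl)oxy]butanoic acid
Product: 8 (S)-4-(allyloxy)-5-[(tert-butyldiphenylsilyl)oxy]-1-diazopentan-2-one, via mixed anhydride 7 (not isolated)
Conditions: i-BuOCOCl, Et3N, Et2O, −20 °C; then CH2N2, Et2O, 0 °C to rt
Reagents that add atoms: diazomethane, C=[N+]=[N-]
Why: Acylation of diazomethane by a mixed carbonic anhydride, the standard mild route to α-diazoketones; it introduces C10 and does not affect C7.

Step 6
Reactants: 8 (S)-4-(allyloxy)-5-[(tert-butyldiphenylsilyl)oxy]-1-diazopentan-2-one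
Product: 10 (2R,5S)-2-allyl-5-{[(tert-butyldiphenylsilyl)oxy]methyl}dihydrofuran-3(2H)-one, via oxonium ylide 9 (not isolated)
Conditions: Cu(acac)2 (5 mol %), THF, reflux, slow addition of 8
Reagents that add atoms: none
Why: The divalent copper chelate Cu(acac)2 decomposes 8 with loss of N2 to an electrophilic copper carbenoid at C10, and the allyl ether oxygen on C7, five atoms away, adds to it to close the five-membered cyclic oxonium ylide 9 (ring closure by O–C10 bond formation). The ylide, free or copper-bound, then undergoes a concerted suprafacial [2,3]-sigmatropic shift through a five-membered envelope transition state: C10 bonds to the former alkene terminus (now C11) while the O–CH2 bond breaks. The closest known reaction type is the copper-catalysed oxonium ylide formation and [2,3] rearrangement of allyl ethers of diazoketones, which gives trans-2,5-dialkyltetrahydrofuran-3-ones. The new stereocentre C10 is controlled by C7: the silyloxymethyl group sits pseudo-equatorial in the envelope and the allyl group migrates across the face away from it, so the two substituents end up trans (2R,5S). The step needs ylide formation in preference to 1,5 C–H insertion at the silyloxy-bearing C6 and to cyclopropanation, the [2,3] shift in preference to a [1,2] shift, and trans in preference to cis delivery. These are secured by the acetylacetonate copper carbenoid, which prefers lone pairs to C–H bonds more than dirhodium tetracarboxylates do, by the allyl group, which opens the symmetry-allowed five-centre pathway, and by the bulk of the C7 substituent. Slow addition keeps the diazoketone concentration low and suppresses carbene dimerisation.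

Step 7
Reactants: 10 (2R,5S)-2-allyl-5-{[(tert-butyldiphenylsilyl)oxy]methyl}dihydrofuran-3(2H)-one
Product: 11 (2R,5S)-2-allyl-5-{[(tert-butyldiphenylsilyl)oxy]methyl}tetrahydrofuran-3-ol (both C3 epimers)
Conditions: NaBH4, MeOH, −20 °C
Reagents that add atoms: none
Why: Hydride reduction of the ketone at low temperature, fast enough to precede enolisation toward C10; the configuration of the new carbinol is irrelevant because C9 becomes a methylene group in step 9.

Step 8
Reactants: 11 (2R,5S)-2-allyl-5-{[(tert-butyldiphenylsilyl)oxy]methyl}tetrahydrofuran-3-ol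
Product: 12 O-[(2R,5S)-2-allyl-5-{[(tert-butyldiphenylsilyl)oxy]methyl}tetrahydrofuran-3-yl] 1H-imidazole-1-carbothioate (both C3 epimers)
Conditions: 1,1'-thiocarbonyldiimidazole, DMAP (cat.), THF, 65 °C
Reagents that add atoms: 1,1'-thiocarbonyldiimidazole, S=C(n1ccnc1)n1ccnc1
Why: Thioacylation of the secondary alcohol under neutral conditions, which avoids the strong base of xanthate formation next to the ring oxygen.

Step 9
Reactants: 12 O-[(2R,5S)-2-allyl-5-{[(tert-butyldiphenylsilyl)oxy]methyl}tetrahydrofuran-3-yl] 1H-imidazole-1-carbothioate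
Product: 13 tert-butyl{[(2S,5S)-5-allyltetrahydrofuran-2-yl]methoxy}diphenylsilane
Conditions: Bu3SnH, AIBN (cat.), toluene, 100 °C
Reagents that add atoms: none
Why: Barton–McCombie deoxygenation: the stannyl radical adds to the thiocarbonyl group, the C9–O bond fragments and the C9 radical takes hydrogen from Bu3SnH. The radical has no productive cyclisation onto the allyl group and does not expel the ring oxygen, so C7 and C10 are untouched (the descriptor at C10 changes only through ligand priorities).

Step 10
Reactants: 13 tert-butyl{[(2S,5S)-5-allyltetrahydrofuran-2-yl]methoxy}diphenylsilane; 14 6-bromohex-1-ene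
Product: 15 {[(2S,5S)-5-(7-bromohept-2-en-1-yl)tetrahydrofuran-2-yl]methoxy}(tert-butyl)diphenylsilane (E/Z mixture)
Conditions: second-generation Grubbs catalyst (5 mol %), 14 (4 equiv), CH2Cl2, 40 °C
Reagents that add atoms: none
Why: Olefin cross metathesis between two unhindered terminal alkenes; an excess of the inexpensive partner 14 drives 13 to the cross product, and the alkene geometry is irrelevant because the bond is hydrogenated next.

Step 11
Reactants: 15 {[(2S,5S)-5-(7-bromohept-2-en-1-yl)tetrahydrofuran-2-yl]methoxy}(tert-butyl)diphenylsilane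
Product: 16 {[(2S,5R)-5-(7-bromoheptyl)tetrahydrofuran-2-yl]methoxy}(tert-butyl)diphenylsilane
Conditions: H2 (1 atm), PtO2, EtOAc, rt
Reagents that add atoms: none
Why: Heterogeneous hydrogenation of a disubstituted alkene; PtO2 in a neutral solvent leaves the primary C–Br bond and the silyl ether intact, and this is the last point at which hydrogenation is permissible.

Step 12
Reactants: 16 {[(2S,5R)-5-(7-bromoheptyl)tetrahydrofuran-2-yl]methoxy}(tert-butyl)diphenylsilane
Product: 17 {7-[(2R,5S)-5-{[(tert-butyldiphenylsilyl)oxy]methyl}tetrahydrofuran-2-yl]heptyl}triphenylphosphonium bromide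
Conditions: PPh3, MeCN, 80 °C
Reagents that add atoms: triphenylphosphine, c1ccc(cc1)P(c1ccccc1)c1ccccc1
Why: SN2 quaternisation of triphenylphosphine by a primary alkyl bromide.

Step 13
Reactants: 18 pent-4-enal
Product: 19 (E)-hepta-2,6-dienal
Conditions: Ph3P=CHCHO (1.0 equiv), toluene, 80 °C
Reagents that add atoms: (triphenylphosphoranylidene)acetaldehyde, O=CC=P(c1ccccc1)(c1ccccc1)c1ccccc1
Why: Wittig reaction with the stabilised formyl ylide, which gives E-enals; one equivalent of ylide limits a second homologation of the less electrophilic enal 19.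

Step 14
Reactants: 17 {7-[(2R,5S)-5-{[(tert-butyldiphenylsilyl)oxy]methyl}tetrahydrofuran-2-yl]heptyl}triphenylphosphonium bromide; 19 (E)-hepta-2,6-dienal
Product: 21 tert-butyldiphenyl{[(2S,5R)-5-[(7Z,9E)-tetradeca-7,9,13-trien-1-yl]tetrahydrofuran-2-yl]methoxy}silane, via phosphorus ylide 20 (not isolated)
Conditions: NaN(SiMe3)2, THF, −78 to 0 °C; then 19, −78 °C to rt
Reagents that add atoms: none
Why: Wittig olefination of a lithium-free non-stabilised ylide with an α,β-unsaturated aldehyde: kinetically controlled cis-oxaphosphetane formation makes the new C17=C18 bond Z, and the 19E bond of 19 is carried through unchanged. 1,2-Addition is the normal course of such ylides with enals.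

Step 15
Reactants: 21 tert-butyldiphenyl{[(2S,5R)-5-[(7Z,9E)-tetradeca-7,9,13-trien-1-yl]tetrahydrofuran-2-yl]methoxy}silane
Product: 22 [(2S,5R)-5-[(7Z,9E)-tetradeca-7,9,13-trien-1-yl]tetrahydrofuran-2-yl]methanol
Conditions: Bu4NF, THF, 0 °C to rt
Reagents that add atoms: none
Why: Fluoride cleavage of the primary silyl ether; the triene and the ring are inert to fluoride.

Step 16
Reactants: 22 [(2S,5R)-5-[(7Z,9E)-tetradeca-7,9,13-trien-1-yl]tetrahydrofuran-2-yl]methanol
Product: 23 (2S,5R)-5-[(7Z,9E)-tetradeca-7,9,13-trien-1-yl]tetrahydrofuran-2-carbaldehyde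
Conditions: Dess–Martin periodinane, NaHCO3, CH2Cl2, 0 °C to rt
Reagents that add atoms: none
Why: Dess–Martin oxidation under buffered, non-basic conditions that neither epimerise the α-alkoxy aldehyde at C7 nor touch the triene; 23 is used at once without chromatography.

Step 17
Reactants: 24 propane-1,3-diol
Product: 25 3-[(tert-butyldiphenylsilyl)oxy]propan-1-ol
Conditions: NaH (1.0 equiv), THF, 0 °C to rt; then TBDPSCl (1.0 equiv)
Reagents that add atoms: tert-butylchlorodiphenylsilane, CC(C)(C)[Si](Cl)(c1ccccc1)c1ccccc1
Why: Monosilylation of a symmetrical diol through its sparingly soluble monosodium alkoxide, which reacts once.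

Step 18
Reactants: 25 3-[(tert-butyldiphenylsilyl)oxy]propan-1-ol
Product: 26 3-[(tert-butyldiphenylsilyl)oxy]propanal
Conditions: Dess–Martin periodinane, NaHCO3, CH2Cl2, rt
Reagents that add atoms: none
Why: Dess–Martin oxidation; the neutral conditions avoid β-elimination of the silyloxy group from the aldehyde.

Step 19
Reactants: 26 3-[(tert-butyldiphenylsilyl)oxy]propanal
Product: 27 (S)-1-[(tert-butyldiphenylsilyl)oxy]hex-5-en-3-ol
Conditions: (−)-Ipc2B(allyl), Et2O, −78 °C; then NaOH, H2O2, 0 °C to rt
Reagents that add atoms: (−)-B-allyldiisopinocampheylborane, C[C@H]1[C@@H](C[C@@H]2C[C@H]1C2(C)C)B(CC=C)[C@@H]1C[C@@H]2C[C@H]([C@H]1C)C2(C)C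
Why: Brown allylation: the allylborane derived from (+)-α-pinene transfers allyl through a chair six-membered transition state and, with unbranched β-alkoxy aldehydes, should give the (S)-homoallylic alcohol. This reagent-controlled step sets C3 of the target in the configuration that the later inversion requires.

Step 20
Reactants: 27 (S)-1-[(tert-butyldiphenylsilyl)oxy]hex-5-en-3-ol
Product: 28 (S)-tert-butyldiphenyl({3-[(triethylsilyl)oxy]hex-5-en-1-yl}oxy)silane
Conditions: TESCl, imidazole, CH2Cl2, 0 °C
Reagents that add atoms: chlorotriethylsilane, CC[Si](Cl)(CC)CC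
Why: Silylation of the secondary alcohol with a group that can later be removed by mild acid in the presence of the tert-butyldiphenylsilyl ether.

Step 21
Reactants: 28 (S)-tert-butyldiphenyl({3-[(triethylsilyl)oxy]hex-5-en-1-yl}oxy)silane
Product: 30 (S)-5-[(tert-butyldiphenylsilyl)oxy]-3-[(triethylsilyl)oxy]pentan-1-ol, via aldehyde 29 (not isolated)
Conditions: O3, CH2Cl2/MeOH, −78 °C; Me2S; then NaBH4, 0 °C
Reagents that add atoms: ozone, [O-][O+]=O
Why: Ozonolysis of the terminal alkene removes the surplus carbon, and reduction in the same flask takes aldehyde 29 to the primary alcohol; both silyl ethers tolerate the conditions and no other alkene is present in this fragment.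

Step 22
Reactants: 30 (S)-5-[(tert-butyldiphenylsilyl)oxy]-3-[(triethylsilyl)oxy]pentan-1-ol
Product: 31 (R)-tert-butyl({5-iodo-3-[(triethylsilyl)oxy]pentyl}oxy)diphenylsilane
Conditions: I2, PPh3, imidazole, CH2Cl2, 0 °C to rt
Reagents that add atoms: iodine, II
Why: Appel-type iodination of a primary alcohol (SN2 on the alkoxyphosphonium ion); the imidazole buffer preserves the triethylsilyl ether, and the change of descriptor is only a change of ligand priorities.

Step 23
Reactants: 23 (2S,5R)-5-[(7Z,9E)-tetradeca-7,9,13-trien-1-yl]tetrahydrofuran-2-carbaldehyde; 31 (R)-tert-butyl({5-iodo-3-[(triethylsilyl)oxy]pentyl}oxy)diphenylsilane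
Product: 34 (1S,4S)-6-[(tert-butyldiphenylsilyl)oxy]-1-[(2S,5R)-5-[(7Z,9E)-tetradeca-7,9,13-trien-1-yl]tetrahydrofuran-2-yl]-4-[(triethylsilyl)oxy]hexan-1-ol, via alkyllithium 32 (not isolated), via alkylmagnesium bromide 33 (not isolated)
Conditions: 31 (1.8 equiv), t-BuLi (2.1 equiv per 31), Et2O, −78 °C; MgBr2·OEt2, −78 to −20 °C; then 23 precomplexed with MgBr2·OEt2 in CH2Cl2, −78 °C
Reagents that add atoms: none
Why: Cram-chelate addition: magnesium bridges the aldehyde oxygen and the ring oxygen of 23 in weakly coordinating solvents, and the alkylmagnesium 33 (from iodine–lithium exchange of 31 and transmetalation) attacks the exposed face to give the threo (6S,7S) alcohol. The C3 stereocentre arrives unchanged in the fragment.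

Step 24
Reactants: 34 (1S,4S)-6-[(tert-butyldiphenylsilyl)oxy]-1-[(2S,5R)-5-[(7Z,9E)-tetradeca-7,9,13-trien-1-yl]tetrahydrofuran-2-yl]-4-[(triethylsilyl)oxy]hexan-1-ol
Product: 35 (1S,4S)-6-[(tert-butyldiphenylsilyl)oxy]-1-[(2S,5R)-5-[(7Z,9E)-tetradeca-7,9,13-trien-1-yl]tetrahydrofuran-2-yl]hexane-1,4-diol
Conditions: PPTS (cat.), MeOH/CH2Cl2, 0 °C
Reagents that add atoms: none
Why: Acid-catalysed methanolysis of the secondary triethylsilyl ether, which is far more labile than the primary tert-butyldiphenylsilyl ether; the mild acid does not isomerise the Z,E-diene.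

Step 25
Reactants: 35 (1S,4S)-6-[(tert-butyldiphenylsilyl)oxy]-1-[(2S,5R)-5-[(7Z,9E)-tetradeca-7,9,13-trien-1-yl]tetrahydrofuran-2-yl]hexane-1,4-diol
Product: 36 (1S,4S)-6-[(tert-butyldiphenylsilyl)oxy]-1-[(2S,5R)-5-[(7Z,9E)-tetradeca-7,9,13-trien-1-yl]tetrahydrofuran-2-yl]hexane-1,4-diyl dimethanesulfonate
Conditions: MsCl, Et3N, DMAP (cat.), CH2Cl2, 0 °C
Reagents that add atoms: methanesulfonyl chloride, CS(=O)(=O)Cl
Why: Sulfonylation of both secondary alcohols through sulfene; the C–O bonds are not broken, so C3 and C6 keep their configuration.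

Step 26
Reactants: 36 (1S,4S)-6-[(tert-butyldiphenylsilyl)oxy]-1-[(2S,5R)-5-[(7Z,9E)-tetradeca-7,9,13-trien-1-yl]tetrahydrofuran-2-yl]hexane-1,4-diyl dimethanesulfonate
Product: 38 tert-butyldiphenyl{2-[(3R,6R)-6-[(2S,5R)-5-[(7Z,9E)-tetradeca-7,9,13-trien-1-yl]tetrahydrofuran-2-yl]-1,2-dioxan-3-yl]ethoxy}silane, via hydroperoxy mesylate 37 (not isolated)
Conditions: 50% aq. H2O2 (excess), KOH, MeOH/THF, 0 °C to rt, high dilution
Reagents that add atoms: hydrogen peroxide, OO
Why: Double SN2 alkylation of hydrogen peroxide by a 1,4-bis-sulfonate, a known route to 3,6-dialkyl-1,2-dioxanes. The hydroperoxide anion displaces the unhindered C3 mesylate with inversion to give 37, whose peroxy anion closes the ring at C6 by 6-exo-tet displacement, again with inversion. The trans (3R,6R) ring therefore follows from the configuration of 36, and the nucleophilic conditions leave the triene alone.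

Step 27
Reactants: 38 tert-butyldiphenyl{2-[(3R,6R)-6-[(2S,5R)-5-[(7Z,9E)-tetradeca-7,9,13-trien-1-yl]tetrahydrofuran-2-yl]-1,2-dioxan-3-yl]ethoxy}silane
Product: 39 2-[(3R,6R)-6-[(2S,5R)-5-[(7Z,9E)-tetradeca-7,9,13-trien-1-yl]tetrahydrofuran-2-yl]-1,2-dioxan-3-yl]ethan-1-ol
Conditions: Bu4NF, AcOH, THF, 0 °C to rt
Reagents that add atoms: none
Why: Fluoride desilylation buffered with acetic acid, so that no free alkoxide is present to start base-induced fragmentation of the peroxide.

Step 28
Reactants: 39 2-[(3R,6R)-6-[(2S,5R)-5-[(7Z,9E)-tetradeca-7,9,13-trien-1-yl]tetrahydrofuran-2-yl]-1,2-dioxan-3-yl]ethan-1-ol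
Product: 41 2-[(3R,6R)-6-[(2S,5R)-5-[(7Z,9E)-tetradeca-7,9,13-trien-1-yl]tetrahydrofuran-2-yl]-1,2-dioxan-3-yl]acetic acid, via aldehyde 40 (not isolated)
Conditions: TEMPO (cat.), PhI(OAc)2, MeCN/aqueous phosphate buffer (pH 7), rt
Reagents that add atoms: water, O
Why: Oxoammonium oxidation of the primary alcohol through aldehyde 40 and its hydrate to the acid under near-neutral, metal-free conditions that dialkyl peroxides and isolated or conjugated alkenes tolerate; no base is present to enolise C2.

## Compound list

1 | dimethyl (S)-malate (dimethyl L-malate) | COC(=O)C[C@H](O)C(=O)OC | starting material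
2 | methyl (S)-3,4-dihydroxybutanoate | COC(=O)C[C@H](O)CO | intermediate
3 | methyl (S)-4-[(tert-butyldiphenylsilyl)oxy]-3-hydroxybutanoate | COC(=O)C[C@H](O)CO[Si](c1ccccc1)(c1ccccc1)C(C)(C)C | intermediate
4 | allyl 2,2,2-trichloroacetimidate | C=CCOC(=N)C(Cl)(Cl)Cl | starting material
5 | methyl (S)-3-(allyloxy)-4-[(tert-butyldiphenylsilyl)oxy]butanoate | COC(=O)C[C@H](OCC=C)CO[Si](c1ccccc1)(c1ccccc1)C(C)(C)C | intermediate
6 | (S)-3-(allyloxy)-4-[(tert-butyldiphenylsilyl)oxy]butanoic acid | OC(=O)C[C@H](OCC=C)CO[Si](c1ccccc1)(c1ccccc1)C(C)(C)C | intermediate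
7 | (S)-3-(allyloxy)-4-[(tert-butyldiphenylsilyl)oxy]butanoic isobutyl carbonic anhydride (mixed anhydride) | CC(C)COC(=O)OC(=O)C[C@H](OCC=C)CO[Si](c1ccccc1)(c1ccccc1)C(C)(C)C | intermediate
8 | (S)-4-(allyloxy)-5-[(tert-butyldiphenylsilyl)oxy]-1-diazopentan-2-one | [N-]=[N+]=CC(=O)C[C@H](OCC=C)CO[Si](c1ccccc1)(c1ccccc1)C(C)(C)C | intermediate
9 | (5S)-1-allyl-5-{[(tert-butyldiphenylsilyl)oxy]methyl}-3-oxotetrahydrofuran-1-ium-2-ide (oxonium ylide) | C=CC[O+]1[CH-]C(=O)C[C@H]1CO[Si](c2ccccc2)(c2ccccc2)C(C)(C)C | intermediate
10 | (2R,5S)-2-allyl-5-{[(tert-butyldiphenylsilyl)oxy]methyl}dihydrofuran-3(2H)-one | C=CC[C@@H]1C(=O)C[C@@H](CO[Si](c2ccccc2)(c2ccccc2)C(C)(C)C)O1 | intermediate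
11 | (2R,5S)-2-allyl-5-{[(tert-butyldiphenylsilyl)oxy]methyl}tetrahydrofuran-3-ol (both C3 epimers) | C=CC[C@@H]1C(O)C[C@@H](CO[Si](c2ccccc2)(c2ccccc2)C(C)(C)C)O1 | intermediate
12 | O-[(2R,5S)-2-allyl-5-{[(tert-butyldiphenylsilyl)oxy]methyl}tetrahydrofuran-3-yl] 1H-imidazole-1-carbothioate (both C3 epimers) | C=CC[C@@H]1C(OC(=S)n2ccnc2)C[C@@H](CO[Si](c2ccccc2)(c2ccccc2)C(C)(C)C)O1 | intermediate
13 | tert-butyl{[(2S,5S)-5-allyltetrahydrofuran-2-yl]methoxy}diphenylsilane | C=CC[C@@H]1CC[C@@H](CO[Si](c2ccccc2)(c2ccccc2)C(C)(C)C)O1 | intermediate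
14 | 6-bromohex-1-ene | C=CCCCCBr | starting material
15 | {[(2S,5S)-5-(7-bromohept-2-en-1-yl)tetrahydrofuran-2-yl]methoxy}(tert-butyl)diphenylsilane (E/Z mixture) | BrCCCCC=CC[C@@H]1CC[C@@H](CO[Si](c2ccccc2)(c2ccccc2)C(C)(C)C)O1 | intermediate
16 | {[(2S,5R)-5-(7-bromoheptyl)tetrahydrofuran-2-yl]methoxy}(tert-butyl)diphenylsilane | BrCCCCCCC[C@@H]1CC[C@@H](CO[Si](c2ccccc2)(c2ccccc2)C(C)(C)C)O1 | intermediate
17 | {7-[(2R,5S)-5-{[(tert-butyldiphenylsilyl)oxy]methyl}tetrahydrofuran-2-yl]heptyl}triphenylphosphonium bromide | [Br-].c1ccccc1[P+](c1ccccc1)(c1ccccc1)CCCCCCC[C@@H]1CC[C@@H](CO[Si](c2ccccc2)(c2ccccc2)C(C)(C)C)O1 | intermediate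
18 | pent-4-enal | C=CCCC=O | starting material
19 | (E)-hepta-2,6-dienal | C=CCC/C=C/C=O | intermediate
20 | {7-[(2R,5S)-5-{[(tert-butyldiphenylsilyl)oxy]methyl}tetrahydrofuran-2-yl]heptylidene}triphenyl-λ5-phosphane (ylide) | c1ccccc1P(c1ccccc1)(c1ccccc1)=CCCCCCC[C@@H]1CC[C@@H](CO[Si](c2ccccc2)(c2ccccc2)C(C)(C)C)O1 | intermediate
21 | tert-butyldiphenyl{[(2S,5R)-5-[(7Z,9E)-tetradeca-7,9,13-trien-1-yl]tetrahydrofuran-2-yl]methoxy}silane | C=CCC/C=C/C=C\CCCCCC[C@@H]1CC[C@@H](CO[Si](c2ccccc2)(c2ccccc2)C(C)(C)C)O1 | intermediate
22 | [(2S,5R)-5-[(7Z,9E)-tetradeca-7,9,13-trien-1-yl]tetrahydrofuran-2-yl]methanol | C=CCC/C=C/C=C\CCCCCC[C@@H]1CC[C@@H](CO)O1 | intermediate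
23 | (2S,5R)-5-[(7Z,9E)-tetradeca-7,9,13-trien-1-yl]tetrahydrofuran-2-carbaldehyde | C=CCC/C=C/C=C\CCCCCC[C@@H]1CC[C@@H](C=O)O1 | intermediate
24 | propane-1,3-diol | OCCCO | starting material
25 | 3-[(tert-butyldiphenylsilyl)oxy]propan-1-ol | OCCCO[Si](c1ccccc1)(c1ccccc1)C(C)(C)C | intermediate
26 | 3-[(tert-butyldiphenylsilyl)oxy]propanal | O=CCCO[Si](c1ccccc1)(c1ccccc1)C(C)(C)C | intermediate
27 | (S)-1-[(tert-butyldiphenylsilyl)oxy]hex-5-en-3-ol | C=CC[C@@H](CCO[Si](c1ccccc1)(c1ccccc1)C(C)(C)C)O | intermediate
28 | (S)-tert-butyldiphenyl({3-[(triethylsilyl)oxy]hex-5-en-1-yl}oxy)silane | C=CC[C@@H](CCO[Si](c1ccccc1)(c1ccccc1)C(C)(C)C)O[Si](CC)(CC)CC | intermediate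
29 | (R)-5-[(tert-butyldiphenylsilyl)oxy]-3-[(triethylsilyl)oxy]pentanal | O=CC[C@@H](CCO[Si](c1ccccc1)(c1ccccc1)C(C)(C)C)O[Si](CC)(CC)CC | intermediate
30 | (S)-5-[(tert-butyldiphenylsilyl)oxy]-3-[(triethylsilyl)oxy]pentan-1-ol | OCC[C@@H](CCO[Si](c1ccccc1)(c1ccccc1)C(C)(C)C)O[Si](CC)(CC)CC | intermediate
31 | (R)-tert-butyl({5-iodo-3-[(triethylsilyl)oxy]pentyl}oxy)diphenylsilane | ICC[C@@H](CCO[Si](c1ccccc1)(c1ccccc1)C(C)(C)C)O[Si](CC)(CC)CC | intermediate
32 | {(S)-5-[(tert-butyldiphenylsilyl)oxy]-3-[(triethylsilyl)oxy]pentyl}lithium | [Li]CC[C@@H](CCO[Si](c1ccccc1)(c1ccccc1)C(C)(C)C)O[Si](CC)(CC)CC | intermediate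
33 | {(R)-5-[(tert-butyldiphenylsilyl)oxy]-3-[(triethylsilyl)oxy]pentyl}magnesium bromide | Br[Mg]CC[C@@H](CCO[Si](c1ccccc1)(c1ccccc1)C(C)(C)C)O[Si](CC)(CC)CC | intermediate
34 | (1S,4S)-6-[(tert-butyldiphenylsilyl)oxy]-1-[(2S,5R)-5-[(7Z,9E)-tetradeca-7,9,13-trien-1-yl]tetrahydrofuran-2-yl]-4-[(triethylsilyl)oxy]hexan-1-ol | C=CCC/C=C/C=C\CCCCCC[C@@H]1CC[C@@H]([C@@H](O)CC[C@@H](CCO[Si](c2ccccc2)(c2ccccc2)C(C)(C)C)O[Si](CC)(CC)CC)O1 | intermediate
35 | (1S,4S)-6-[(tert-butyldiphenylsilyl)oxy]-1-[(2S,5R)-5-[(7Z,9E)-tetradeca-7,9,13-trien-1-yl]tetrahydrofuran-2-yl]hexane-1,4-diol | C=CCC/C=C/C=C\CCCCCC[C@@H]1CC[C@@H]([C@@H](O)CC[C@@H](CCO[Si](c2ccccc2)(c2ccccc2)C(C)(C)C)O)O1 | intermediate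
36 | (1S,4S)-6-[(tert-butyldiphenylsilyl)oxy]-1-[(2S,5R)-5-[(7Z,9E)-tetradeca-7,9,13-trien-1-yl]tetrahydrofuran-2-yl]hexane-1,4-diyl dimethanesulfonate | C=CCC/C=C/C=C\CCCCCC[C@@H]1CC[C@@H]([C@@H](OS(C)(=O)=O)CC[C@@H](CCO[Si](c2ccccc2)(c2ccccc2)C(C)(C)C)OS(C)(=O)=O)O1 | intermediate
37 | (1S,4R)-6-[(tert-butyldiphenylsilyl)oxy]-4-hydroperoxy-1-[(2S,5R)-5-[(7Z,9E)-tetradeca-7,9,13-trien-1-yl]tetrahydrofuran-2-yl]hexyl methanesulfonate | C=CCC/C=C/C=C\CCCCCC[C@@H]1CC[C@@H]([C@@H](OS(C)(=O)=O)CC[C@H](CCO[Si](c2ccccc2)(c2ccccc2)C(C)(C)C)OO)O1 | intermediate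
38 | tert-butyldiphenyl{2-[(3R,6R)-6-[(2S,5R)-5-[(7Z,9E)-tetradeca-7,9,13-trien-1-yl]tetrahydrofuran-2-yl]-1,2-dioxan-3-yl]ethoxy}silane | C=CCC/C=C/C=C\CCCCCC[C@@H]1CC[C@@H]([C@H]2CC[C@H](CCO[Si](c3ccccc3)(c3ccccc3)C(C)(C)C)OO2)O1 | intermediate
39 | 2-[(3R,6R)-6-[(2S,5R)-5-[(7Z,9E)-tetradeca-7,9,13-trien-1-yl]tetrahydrofuran-2-yl]-1,2-dioxan-3-yl]ethan-1-ol | C=CCC/C=C/C=C\CCCCCC[C@@H]1CC[C@@H]([C@H]2CC[C@H](CCO)OO2)O1 | intermediate
40 | 2-[(3R,6R)-6-[(2S,5R)-5-[(7Z,9E)-tetradeca-7,9,13-trien-1-yl]tetrahydrofuran-2-yl]-1,2-dioxan-3-yl]acetaldehyde | C=CCC/C=C/C=C\CCCCCC[C@@H]1CC[C@@H]([C@H]2CC[C@H](CC=O)OO2)O1 | intermediate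
41 | 2-[(3R,6R)-6-[(2S,5R)-5-[(7Z,9E)-tetradeca-7,9,13-trien-1-yl]tetrahydrofuran-2-yl]-1,2-dioxan-3-yl]acetic acid | C=CCC/C=C/C=C\CCCCCC[C@@H]1CC[C@@H]([C@H]2CC[C@H](CC(=O)O)OO2)O1 | target

## Step count and risk

Total step count: 28. Longest linear sequence: 21 steps (steps 1–12, 14–16 and 23–28). Side branches: step 13 (enal 19) and steps 17–22 (iodide 31).

**Step 6 (key step).** The carbenoid may be diverted into 1,5 C–H insertion at the silyloxy-bearing C6, a [1,2] shift or dimerisation. Facial discrimination in ylide 9 may be incomplete, and the α-alkoxy ketone 10 may epimerise at C10 during isolation. Fallback, setting out from 8 and returning at 13 (it bypasses steps 6–9):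
- Wolff rearrangement of 8 (PhCO2Ag, Et3N, MeOH) should give methyl (S)-4-(allyloxy)-5-[(tert-butyldiphenylsilyl)oxy]pentanoate F1.
- Isomerisation of the allyl ether with [Ir(cod)(PMePh2)2]PF6 (activated with H2, THF) gives methyl (S)-5-[(tert-butyldiphenylsilyl)oxy]-4-(prop-1-en-1-yloxy)pentanoate F2.
- Dilute acid in acetone hydrolyses F2 and lactonises it to (S)-5-{[(tert-butyldiphenylsilyl)oxy]methyl}dihydrofuran-2(3H)-one F3.
- Reduction with i-Bu2AlH at −78 °C gives (5S)-5-{[(tert-butyldiphenylsilyl)oxy]methyl}tetrahydrofuran-2-ol F4, and acetylation (Ac2O, pyridine) gives (5S)-5-{[(tert-butyldiphenylsilyl)oxy]methyl}tetrahydrofuran-2-yl acetate F5.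
- Allyltrimethylsilane with BF3·OEt2 at −78 °C then adds to the five-membered oxocarbenium ion preferentially trans to the C7 substituent (Hosomi–Sakurai-type C-glycosylation) to give 13 after removal of the cis isomer.

**Step 26.** The closure at C6, a secondary carbon flanked by the ring oxygen, may be slower than E2 elimination of either mesylate, intermolecular alkylation of 37, or base-induced fragmentation of the dioxane once formed. Participation of the tetrahydrofuran oxygen at C6 could also erode the inversion. Fallback, setting out from 36 and returning at 38, with the two alkylations separated: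
- The unhindered C3 mesylate alone is displaced by 2-methoxypropan-2-yl hydroperoxide with CsOH in DMF at 0 °C to give (1S,4R)-6-[(tert-butyldiphenylsilyl)oxy]-4-[(2-methoxypropan-2-yl)peroxy]-1-[(2S,5R)-5-[(7Z,9E)-tetradeca-7,9,13-trien-1-yl]tetrahydrofuran-2-yl]hexyl methanesulfonate F6.
- Aqueous acetic acid in THF unmasks the hydroperoxide 37, which is now isolated.
- Ring closure is run as a separate dilute intramolecular alkylation with KOt-Bu and 18-crown-6 in THF at low temperature to give 38.

**Step 23.** Facial selectivity may be poor if the magnesium chelate is incomplete and open-chain Felkin–Anh addition competes. The γ-silyloxy alkyllithium 32 may undergo silyl migration from oxygen to carbon on warming. Fallback, setting out from 34 obtained as a mixture with its C6 epimer and returning at 34: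
- Dess–Martin oxidation of the mixture gives (S)-6-[(tert-butyldiphenylsilyl)oxy]-1-[(2S,5R)-5-[(7Z,9E)-tetradeca-7,9,13-trien-1-yl]tetrahydrofuran-2-yl]-4-[(triethylsilyl)oxy]hexan-1-one F7.
- Reduction with LiBH(s-Bu)3 in THF at −78 °C delivers hydride in the Felkin–Anh sense, which for an α-alkoxy ketone gives the threo alcohol 34.

**Step 14.** Z selectivity may be incomplete through stereochemical drift of the oxaphosphetane, and the base-sensitive enal 19 may be lost to side reactions. Fallback, setting out from 16 and returning at 21, building the diene by sp2–sp2 coupling: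
- Kornblum oxidation of 16 (DMSO, NaHCO3, 100 °C) gives 7-[(2R,5S)-5-{[(tert-butyldiphenylsilyl)oxy]methyl}tetrahydrofuran-2-yl]heptanal F8.
- Stork–Zhao olefination (Ph3P+CH2I I−, NaN(SiMe3)2, THF, −78 °C) gives tert-butyl{[(2S,5R)-5-[(Z)-8-iodooct-7-en-1-yl]tetrahydrofuran-2-yl]methoxy}diphenylsilane F9.
- Suzuki coupling of F9 (Pd(PPh3)4, K3PO4, THF/H2O) with 2-[(E)-hexa-1,5-dien-1-yl]-4,4,5,5-tetramethyl-1,3,2-dioxaborolane F10, made from hex-5-en-1-yne and pinacolborane with Cp2Zr(H)Cl (cat.), gives 21 with retention of both alkene geometries.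

## Further compounds

F1 | step 6 | methyl (S)-4-(allyloxy)-5-[(tert-butyldiphenylsilyl)oxy]pentanoate | COC(=O)CC[C@H](OCC=C)CO[Si](c1ccccc1)(c1ccccc1)C(C)(C)C
F2 | step 6 | methyl (S)-5-[(tert-butyldiphenylsilyl)oxy]-4-(prop-1-en-1-yloxy)pentanoate | COC(=O)CC[C@H](OC=CC)CO[Si](c1ccccc1)(c1ccccc1)C(C)(C)C
F3 | step 6 | (S)-5-{[(tert-butyldiphenylsilyl)oxy]methyl}dihydrofuran-2(3H)-one | O=C1CC[C@@H](CO[Si](c2ccccc2)(c2ccccc2)C(C)(C)C)O1
F4 | step 6 | (5S)-5-{[(tert-butyldiphenylsilyl)oxy]methyl}tetrahydrofuran-2-ol (both anomers) | OC1CC[C@@H](CO[Si](c2ccccc2)(c2ccccc2)C(C)(C)C)O1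
F5 | step 6 | (5S)-5-{[(tert-butyldiphenylsilyl)oxy]methyl}tetrahydrofuran-2-yl acetate (both anomers) | CC(=O)OC1CC[C@@H](CO[Si](c2ccccc2)(c2ccccc2)C(C)(C)C)O1
F6 | step 26 | (1S,4R)-6-[(tert-butyldiphenylsilyl)oxy]-4-[(2-methoxypropan-2-yl)peroxy]-1-[(2S,5R)-5-[(7Z,9E)-tetradeca-7,9,13-trien-1-yl]tetrahydrofuran-2-yl]hexyl methanesulfonate | C=CCC/C=C/C=C\CCCCCC[C@@H]1CC[C@@H]([C@@H](OS(C)(=O)=O)CC[C@H](CCO[Si](c2ccccc2)(c2ccccc2)C(C)(C)C)OOC(C)(C)OC)O1
F7 | step 23 | (S)-6-[(tert-butyldiphenylsilyl)oxy]-1-[(2S,5R)-5-[(7Z,9E)-tetradeca-7,9,13-trien-1-yl]tetrahydrofuran-2-yl]-4-[(triethylsilyl)oxy]hexan-1-one | C=CCC/C=C/C=C\CCCCCC[C@@H]1CC[C@@H](C(=O)CC[C@@H](CCO[Si](c2ccccc2)(c2ccccc2)C(C)(C)C)O[Si](CC)(CC)CC)O1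
F8 | step 14 | 7-[(2R,5S)-5-{[(tert-butyldiphenylsilyl)oxy]methyl}tetrahydrofuran-2-yl]heptanal | O=CCCCCCC[C@@H]1CC[C@@H](CO[Si](c2ccccc2)(c2ccccc2)C(C)(C)C)O1
F9 | step 14 | tert-butyl{[(2S,5R)-5-[(Z)-8-iodooct-7-en-1-yl]tetrahydrofuran-2-yl]methoxy}diphenylsilane | I/C=C\CCCCCC[C@@H]1CC[C@@H](CO[Si](c2ccccc2)(c2ccccc2)C(C)(C)C)O1
F10 | step 14 | 2-[(E)-hexa-1,5-dien-1-yl]-4,4,5,5-tetramethyl-1,3,2-dioxaborolane | C=CCC/C=C/B1OC(C)(C)C(C)(C)O1
A1 | alternative 1 | tert-butyl{2-[(3S,6R)-6-[(2S,5R)-5-{7-[(tert-butyldimethylsilyl)oxy]heptyl}tetrahydrofuran-2-yl]-3,6-dihydro-1,2-dioxin-3-yl]ethoxy}diphenylsilane | CC(C)(C)[Si](C)(C)OCCCCCCC[C@@H]1CC[C@@H]([C@H]2C=C[C@H](CCO[Si](c3ccccc3)(c3ccccc3)C(C)(C)C)OO2)O1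
A2 | alternative 2 | Cyrene, (1S,5R)-6,8-dioxabicyclo[3.2.1]octan-4-one | O=C1CC[C@H]2CO[C@@H]1O2
A3 | alternative 2 | tert-butyldiphenyl{2-[(3R,6R)-6-[(2S,5R)-5-[(7Z,9E)-tetradeca-7,9,13-trien-1-yl]tetrahydrofuran-2-yl]-1,2-dioxan-3-yl]ethoxy}silane | C=CCC/C=C/C=C\CCCCCC[C@@H]1CC[C@@H]([C@H]2CC[C@H](CCO[Si](c3ccccc3)(c3ccccc3)C(C)(C)C)OO2)O1
A4 | alternative 3 | diethyl L-tartrate, diethyl (2R,3R)-2,3-dihydroxybutanedioate | CCOC(=O)[C@H](O)[C@@H](O)C(=O)OCC
A5 | alternative 3 | tert-butyl{2-[(3S,6R)-6-[(2S,5R)-5-{7-[(tert-butyldimethylsilyl)oxy]heptyl}-2,5-dihydrofuran-2-yl]-3,6-dihydro-1,2-dioxin-3-yl]ethoxy}diphenylsilane | CC(C)(C)[Si](C)(C)OCCCCCCC[C@@H]1C=C[C@@H]([C@H]2C=C[C@H](CCO[Si](c3ccccc3)(c3ccccc3)C(C)(C)C)OO2)O1
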